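J cannot be read from the earlier runs, for they report Z and L and never J, so the state of this flask has to be reckoned from what has appeared.

| flask | J | remark | time |
|---|---|---|---|
| eta | 0.067 M | run made earlier |  |
| theta | 0.15 M | run made earlier |  |
| flask | 0.10 M |  | 25 h |

| run | time / h | Z / % | L / % |
|---|---|---|---|
| eta | 2.50 | 0.3 | 5.0 |
| eta | 8.00 | 1.7 | 14.7 |
| eta | 15.0 | 4.8 | 21.8 |
| eta | 20.0 | 7.1 | 23.6 |
| eta | 30.0 | 14.0 | 26.7 |
| theta | 2.50 | 0.9 | 5.8 |
| theta | 5.00 | 0.8 | 9.2 |
| theta | 8.00 | 1.9 | 12.8 |
| theta | 15.0 | 5.4 | 21.1 |
| theta | 30.0 | 16.0 | 26.4 |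

(readings scatter by 0.5 percentage points)

- a reading or a percentage of Z counts all its forms, free or not

- how much Z there is at 25 h, in percent of the J charged
- how much L there is at 25 h, in percent of the J charged
- amount of Z if the flask were left three thousand times as long, in percent of the J charged

Does the charge matter? Little for the sum of L and Z: theta holds twice the charge of eta, yet at 15.0 h that sum reads 26.6% in eta and 26.5% in theta. But Z at 30.0 h reads 14.0% in eta and 16.0% in theta, so I treat percent as roughly a function of time, and I read this flask, whose charge lies between them, from the runs with that caution on Z.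

What do you read at the asked time? Eta has readings on either side, and their midpoints give Z 10.6% and L 25.1%.

What can you freeze for the long wait? Pooling both runs at 8.00 h, where I assume that what J has lost stands as L and Z, gives 0.0211 h⁻¹, the loss constant of J, an apparent first-order rate constant: minus the logarithm of the fraction not yet found as L or Z, divided by the time. It leaves 0.512% of J at 250 h.

And at 30.0 h? The constant leaves 53.1% of J, while L and Z average 41.6%, so a gap of 5.4 percentage points is unaccounted for. If that gap holds, Z ends near 94.6%.

Isn't that weak? Yes: the same reckoning gives 0.61 points at 15.0 h, so freezing the gap is a bet.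

The forecast, calling the steps “close to first order”, gives Z 10.7%, L 25.4% and, in the long run, 92%, which is lower than my figure.

The flask gives Z 10.9%, L 26.1% and, in the long run, 93.9%, and the forecast is right within the tolerance on each.

    J → L (k = 0.0225 h⁻¹)
    L → Z (k = 0.0394 h⁻¹)
    Z ⇌ G (K = 0.778, k = 0.161 h⁻¹)
    Q ⇌ Z, rate k4*(cs4 - [Z]) while solid is left; crystals form when [Z] > cs4 (solubility = 7.90 mM, k = 0.290 h⁻¹)

In this flask at the asked time, 0.0211 h⁻¹ leaves 59.0% of J, and the flask holds 57.0%, with G at 5.97%. The same flask read at 96.0 h is the second test: the constant leaves 13.2% of J, and that flask holds 11.5%. Beside that J it holds L 12.3%, G 7.74% and Z 68.4%, crystals counted.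

The data stem from a simulated flask on assumed constants.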